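**Plan**

Numbering: fragment 1 is the naphthalene with C1 OMe, C3 OH, C4 (axis), C6 CH3, C8 OH (ring A C1–C4, ring B C5–C8); fragment 2 has C1' (axis), C2' CH3, C4' OH, C5' OMe, C6' OH (ring C C1'–C4', ring D C5'–C8', fusion carbons C4a' and C8a').
Retrosynthesis: after removal of three benzyl ethers and rehydration of ring C (C1' tertiary alcohol, C4' ketone), C1'–C2' is cut (key step), then C1'–C8a' (aryllithium plus fragment 1 C4-aldehyde), C3'–C4' (propenyllithium plus ring D aldehyde) and C4–C1' (formylation); in fragment 1, ring B is cut at C5–C6 and C7–C8 (Michael–Dieckmann annulation).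
Enabling feature: C1' and C2' are neighbouring ring C carbons that can both be presented as acceptors from ortho positions of ring D, C1' as a diaryl ketone carbon on C8a' and C2' as the β-carbon of a crotonoyl group on C4a', so a reductive umpolung joins them in a six-membered ring.
Forward order: ring A is bought as ethyl orsellinate, ring B is annulated and C4 formylated; ring D comes from 2,3-dihydroxybenzaldehyde; the halves are joined through C1', oxidised to the keto enone, ring C is closed at the cathode, aromatised and deprotected.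
Stereochemistry: the target has no stereocentre; C1' and C2' of the cyclisation product arise under substrate control and are erased on dehydration; the hindered C4–C1' axis forms in step 15 without control, giving the racemate.

Key step: step 14

Remark: the target SMILES carries no descriptor for the C4–C1' axis, so the racemic biaryl is taken as the goal.
Remark: ethyl orsellinate is used in place of orcinol because its chelated 2-OH allows O1 (methyl) and O3 (benzyl) of fragment 1 to be distinguished by two simple alkylations.
Remark: in step 14 the electrons come from the cathode and the two protons from dimethyl malonate, which is recovered on work-up; bromide is oxidised in the separated anode compartment.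

**Route**

Step 1
Reactants: 1 ethyl 2,4-dihydroxy-6-methylbenzoate (ethyl orsellinate)
Product: 2 ethyl 4-(benzyloxy)-2-hydroxy-6-methylbenzoate
Conditions: BnBr (1.05 equiv), K2CO3, acetone, reflux
Reagents that add atoms: benzyl bromide, BrCc1ccccc1
Why: Williamson etherification under mild base alkylates only the free 4-OH, because the 2-OH is held in a hydrogen bond to the ester carbonyl and is the less nucleophilic oxygen.

Step 2
Reactants: 2 ethyl 4-(benzyloxy)-2-hydroxy-6-methylbenzoate
Product: 3 ethyl 4-(benzyloxy)-2-methoxy-6-methylbenzoate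
Conditions: MeI, K2CO3, DMF, 60 °C
Reagents that add atoms: iodomethane, CI
Why: Williamson methylation in warm DMF overcomes the chelation of the remaining 2-OH, so O1 of fragment 1 ends as the methyl ether and O3 as the benzyl ether.

Step 3
Reactants: 3 ethyl 4-(benzyloxy)-2-methoxy-6-methylbenzoate; 4 methyl (E)-but-2-enoate (methyl crotonate)
Product: 6 methyl 6-(benzyloxy)-1-hydroxy-8-methoxy-3-methyl-3,4-dihydronaphthalene-2-carboxylate (racemic enol form of the β-keto ester), via open-chain Michael adduct enolate 5 (not isolated)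
Conditions: LiN(iPr)2 (1.1 equiv), THF, −78 °C; then 4, −78 °C to rt; then 1 M HCl
Reagents that add atoms: none
Why: Tandem Michael–Dieckmann annulation of an ortho-toluate anion: the benzylic lithium (self-condensation is held back by the flanking methoxy group) adds to C3 of the crotonate and the ester enolate 5 closes ring B on the ethyl ester, the one new stereocentre (C6 of fragment 1) being racemic and removed in step 5.

Step 4
Reactants: 6 methyl 6-(benzyloxy)-1-hydroxy-8-methoxy-3-methyl-3,4-dihydronaphthalene-2-carboxylate
Product: 7 6-(benzyloxy)-8-methoxy-3-methyl-3,4-dihydronaphthalen-1(2H)-one (racemic)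
Conditions: LiCl, DMSO, H2O, 150 °C
Reagents that add atoms: none
Why: Krapcho dealkoxycarbonylation, in which chloride cleaves the methyl ester and the β-keto carboxylate loses CO2 under neutral conditions that leave the aryl ethers untouched.

Step 5
Reactants: 7 6-(benzyloxy)-8-methoxy-3-methyl-3,4-dihydronaphthalen-1(2H)-one
Product: 9 6-(benzyloxy)-8-methoxy-3-methylnaphthalen-1-ol, via 4H-naphthalen-1-one tautomer 8 (not isolated)
Conditions: Pd(OCOCF3)2 (5 mol %), 2-(dimethylamino)pyridine (10 mol %), TsOH (20 mol %), O2 (1 atm), DMSO, 80 °C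
Reagents that add atoms: none
Why: Palladium-catalysed aerobic dehydrogenation of a cyclic ketone, in which β-hydride elimination from the palladium enolate gives enone 8 that tautomerises at once to the naphthol, with O2 as terminal oxidant and the benzyl ether inert in the absence of H2.

Step 6
Reactants: 9 6-(benzyloxy)-8-methoxy-3-methylnaphthalen-1-ol
Product: 10 1,6-bis(benzyloxy)-8-methoxy-3-methylnaphthalene
Conditions: BnBr, K2CO3, DMF, 60 °C
Reagents that add atoms: benzyl bromide, BrCc1ccccc1
Why: Williamson benzylation of the peri-chelated hydroxyl (O8 of fragment 1) needs only warming in DMF and completes the protecting pattern O1 methyl, O3 and O8 benzyl.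

Step 7
Reactants: 10 1,6-bis(benzyloxy)-8-methoxy-3-methylnaphthalene
Product: 12 2,5-bis(benzyloxy)-4-methoxy-7-methylnaphthalene-1-carbaldehyde, via aryl iminium chloride 11 (not isolated)
Conditions: POCl3, DMF, 0 °C to 60 °C; then H2O, 60 °C
Reagents that add atoms: N,N-dimethylformamide, CN(C)C=O; water, O
Why: Vilsmeier–Haack formylation attacks C4 of fragment 1, the α-position para to the C1 methoxy and ortho to the C3 benzyloxy group and hence the most electron-rich site, and hydrolysis of iminium salt 11 gives the aldehyde whose carbon becomes C1'.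

Step 8
Reactants: 13 2,3-dihydroxybenzaldehyde
Product: 14 3-(benzyloxy)-2-hydroxybenzaldehyde
Conditions: NaH (2.2 equiv), DMSO, rt; BnBr (1.0 equiv); then 1 M HCl
Reagents that add atoms: benzyl bromide, BrCc1ccccc1
Why: Williamson alkylation of the dianion, in which the phenoxide at O3 is not stabilised by conjugation with or chelation to the formyl group and is the more nucleophilic, so one equivalent of benzyl bromide gives the 3-benzyl ether (O6' of fragment 2).

Step 9
Reactants: 14 3-(benzyloxy)-2-hydroxybenzaldehyde
Product: 15 3-(benzyloxy)-2-methoxybenzaldehyde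
Conditions: MeI, K2CO3, DMF, rt
Reagents that add atoms: iodomethane, CI
Why: Williamson methylation of the remaining salicylaldehyde-type hydroxyl installs the C5' methoxy group.

Step 10
Reactants: 15 3-(benzyloxy)-2-methoxybenzaldehyde
Product: 16 3-(benzyloxy)-6-bromo-2-methoxybenzaldehyde
Conditions: NBS, DMF, rt, dark
Reagents that add atoms: N-bromosuccinimide, O=C1CCC(=O)N1Br
Why: Electrophilic aromatic bromination goes para to the 3-benzyloxy group (the future C8a'), the stronger donor because the doubly flanked 2-methoxy group is twisted out of conjugation, as is known for 2,3-dialkoxybenzaldehydes.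

Step 11
Reactants: 16 3-(benzyloxy)-6-bromo-2-methoxybenzaldehyde; 17 (E)-1-bromoprop-1-ene
Product: 19 (E)-1-[3-(benzyloxy)-6-bromo-2-methoxyphenyl]but-2-en-1-ol (racemic), via (E)-prop-1-enyllithium 18 (not isolated)
Conditions: 17 (1.3 equiv), t-BuLi (2.6 equiv), Et2O, −78 °C; then 16, THF, −78 °C; then H2O
Reagents that add atoms: none
Why: Bromine–lithium exchange of the vinyl bromide at −78 °C retains the E geometry and the vinyllithium adds 1,2 to the aldehyde faster than it exchanges with the aryl bromide, giving a racemic carbinol whose stereocentre is removed in step 13.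

Step 12
Reactants: 19 (E)-1-[3-(benzyloxy)-6-bromo-2-methoxyphenyl]but-2-en-1-ol; 12 2,5-bis(benzyloxy)-4-methoxy-7-methylnaphthalene-1-carbaldehyde
Product: 21 (E)-1-[3-(benzyloxy)-6-{[2,5-bis(benzyloxy)-4-methoxy-7-methylnaphthalen-1-yl](hydroxy)methyl}-2-methoxyphenyl]but-2-en-1-ol (mixture of racemic diastereomers), via aryllithium lithium alkoxide 20 (not isolated)
Conditions: n-BuLi (2.1 equiv), THF, −78 °C; then 12, −78 °C to 0 °C; then H2O
Reagents that add atoms: none
Why: Ortho-lithiobenzyl alkoxide chemistry, in which the first equivalent of n-BuLi forms the alkoxide, the second effects bromine–lithium exchange and the aryllithium adds to the non-enolisable aldehyde to make the C1'–C8a' bond, the two carbinol centres forming without control because both are oxidised away in step 13.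

Step 13
Reactants: 21 (E)-1-[3-(benzyloxy)-6-{[2,5-bis(benzyloxy)-4-methoxy-7-methylnaphthalen-1-yl](hydroxy)methyl}-2-methoxyphenyl]but-2-en-1-ol
Product: 22 (E)-1-{3-(benzyloxy)-6-[2,5-bis(benzyloxy)-4-methoxy-7-methylnaphthalene-1-carbonyl]-2-methoxyphenyl}but-2-en-1-one
Conditions: Dess–Martin periodinane (3 equiv), NaHCO3, CH2Cl2, 0 °C to rt
Reagents that add atoms: none
Why: Dess–Martin oxidation converts both secondary benzylic alcohols (one also allylic) into ketones under buffered, non-acidic conditions that spare the E-alkene, the benzyl ethers and the electron-rich naphthalene.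

Step 14
Reactants: 22 (E)-1-{3-(benzyloxy)-6-[2,5-bis(benzyloxy)-4-methoxy-7-methylnaphthalene-1-carbonyl]-2-methoxyphenyl}but-2-en-1-one
Product: 24 rac-(3S,4S)-7-(benzyloxy)-4-[2,5-bis(benzyloxy)-4-methoxy-7-methylnaphthalen-1-yl]-4-hydroxy-8-methoxy-3-methyl-3,4-dihydronaphthalen-1(2H)-one (aryl trans to methyl), via ketyl radical anion 23 (not isolated)
Conditions: divided H-cell (glass frit), reticulated vitreous carbon cathode, Pt anode, 0.1 M Et4NBr in DMF in both compartments, 22 (5 mM), dimethyl malonate (3 equiv), controlled potential about −1.7 V vs SCE (set by cyclic voltammetry just past the first wave), 2.1 F/mol, rt; then aq. NH4Cl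
Reagents that add atoms: none
Why: Electron transfer at a potential just past the first wave of the ortho-diacylarene gives the persistent diaryl ketyl radical anion 23, whose carbon C1' adds to the enone β-carbon C2'; the α-keto radical so formed takes up a second electron at once and dimethyl malonate protonates the enolate, the tertiary alkoxide being protonated on work-up. The closest known reaction types are the electroreductive and SmI2 (divalent samarium) ketyl–olefin cyclisations onto α,β-unsaturated carbonyl acceptors and the cathodic cross-coupling of diaryl ketones with the β-carbon of chromones and coumarins. Ring C closes in the 6-endo-trig mode, with C3' and the C4' carbonyl inside the new ring, the same topology as the Michael closure of a 2'-hydroxychalcone to a flavanone. C1' and C2' become stereocentres under substrate control only: the bulky fragment 1 aryl on C1' should settle anti to the C2' methyl group in the half-chair transition state, which leads to the trans isomer shown, and either isomer serves because step 15 erases both centres. The step needs chemoselectivity for intramolecular C–C closure over pinacol dimerisation, over further reduction of the protonated ketyl (whose alkoxide would add to the neighbouring carbonyl) and over saturation of the enone; it is secured by the ortho placement of the two acyl groups on C8a' and C4a' of ring D, by the stabilised and hindered ketyl that cannot dimerise easily, and by dilution, a weak proton donor and a potential held below the second wave. Aryl benzyl and methyl ethers and the product ketone are not reduced at this potential.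

Step 15
Reactants: 24 rac-(3S,4S)-7-(benzyloxy)-4-[2,5-bis(benzyloxy)-4-methoxy-7-methylnaphthalen-1-yl]-4-hydroxy-8-methoxy-3-methyl-3,4-dihydronaphthalen-1(2H)-one
Product: 26 7-(benzyloxy)-4-[2,5-bis(benzyloxy)-4-methoxy-7-methylnaphthalen-1-yl]-8-methoxy-3-methylnaphthalen-1-ol (racemic about the biaryl axis), via 2H-naphthalen-1-one tautomer 25 (not isolated)
Conditions: TsOH·H2O (10 mol %), toluene, 60 °C
Reagents that add atoms: none
Why: Acid-catalysed E1 dehydration, in which the tertiary doubly benzylic C1' alcohol ionises readily (the cation is stabilised by the 2,4-dialkoxynaphthyl group), loss of the C2' proton gives enone 25 and its enolisation is driven by aromatisation of ring C, the C4–C1' axis arising here without control.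

Step 16
Reactants: 26 7-(benzyloxy)-4-[2,5-bis(benzyloxy)-4-methoxy-7-methylnaphthalen-1-yl]-8-methoxy-3-methylnaphthalen-1-ol
Product: 27 5-(4,6-dihydroxy-5-methoxy-2-methylnaphthalen-1-yl)-8-methoxy-3-methylnaphthalene-1,6-diol (CNP0147277.0, racemic about the biaryl axis)
Conditions: H2 (1 atm), Pd/C (10 wt %), EtOAc/MeOH, rt
Reagents that add atoms: none
Why: Catalytic hydrogenolysis cleaves the three aryl benzyl ethers and leaves the methyl ethers and the naphthalene rings intact, which should give the target.

**Compound list**

1 | ethyl 2,4-dihydroxy-6-methylbenzoate (ethyl orsellinate) | CCOC(=O)c1c(C)cc(O)cc1O | starting material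
2 | ethyl 4-(benzyloxy)-2-hydroxy-6-methylbenzoate | CCOC(=O)c1c(C)cc(OCc2ccccc2)cc1O | intermediate
3 | ethyl 4-(benzyloxy)-2-methoxy-6-methylbenzoate | CCOC(=O)c1c(C)cc(OCc2ccccc2)cc1OC | intermediate
4 | methyl (E)-but-2-enoate (methyl crotonate) | C/C=C/C(=O)OC | starting material
5 | lithium enolate of ethyl 4-(benzyloxy)-2-methoxy-6-(4-methoxy-2-methyl-4-oxobutyl)benzoate (racemic Michael adduct) | CCOC(=O)c1c(OC)cc(OCc2ccccc2)cc1CC(C)C=C(O[Li])OC | intermediate (not isolated)
6 | methyl 6-(benzyloxy)-1-hydroxy-8-methoxy-3-methyl-3,4-dihydronaphthalene-2-carboxylate (racemic, enol form) | COC(=O)C1=C(O)c2c(OC)cc(OCc3ccccc3)cc2CC1C | intermediate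
7 | 6-(benzyloxy)-8-methoxy-3-methyl-3,4-dihydronaphthalen-1(2H)-one (racemic) | CC1CC(=O)c2c(OC)cc(OCc3ccccc3)cc2C1 | intermediate
8 | 6-(benzyloxy)-8-methoxy-3-methylnaphthalen-1(4H)-one | CC1=CC(=O)c2c(OC)cc(OCc3ccccc3)cc2C1 | intermediate (not isolated)
9 | 6-(benzyloxy)-8-methoxy-3-methylnaphthalen-1-ol | Cc1cc(O)c2c(OC)cc(OCc3ccccc3)cc2c1 | intermediate
10 | 1,6-bis(benzyloxy)-8-methoxy-3-methylnaphthalene | Cc1cc(OCc2ccccc2)c2c(OC)cc(OCc3ccccc3)cc2c1 | intermediate
11 | N-{[2,5-bis(benzyloxy)-4-methoxy-7-methylnaphthalen-1-yl]methylidene}-N-methylmethanaminium chloride | C[N+](C)=Cc1c(OCc2ccccc2)cc(OC)c2c(OCc3ccccc3)cc(C)cc12.[Cl-] | intermediate (not isolated)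
12 | 2,5-bis(benzyloxy)-4-methoxy-7-methylnaphthalene-1-carbaldehyde | O=Cc1c(OCc2ccccc2)cc(OC)c2c(OCc3ccccc3)cc(C)cc12 | intermediate
13 | 2,3-dihydroxybenzaldehyde | O=Cc1cccc(O)c1O | starting material
14 | 3-(benzyloxy)-2-hydroxybenzaldehyde | O=Cc1cccc(OCc2ccccc2)c1O | intermediate
15 | 3-(benzyloxy)-2-methoxybenzaldehyde | COc1c(C=O)cccc1OCc1ccccc1 | intermediate
16 | 3-(benzyloxy)-6-bromo-2-methoxybenzaldehyde | COc1c(OCc2ccccc2)ccc(Br)c1C=O | intermediate
17 | (E)-1-bromoprop-1-ene | C/C=C/Br | starting material
18 | (E)-prop-1-enyllithium | C/C=C/[Li] | intermediate (not isolated)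
19 | (E)-1-[3-(benzyloxy)-6-bromo-2-methoxyphenyl]but-2-en-1-ol (racemic) | C/C=C/C(O)c1c(Br)ccc(OCc2ccccc2)c1OC | intermediate
20 | lithium (E)-1-[3-(benzyloxy)-6-lithio-2-methoxyphenyl]but-2-en-1-olate | C/C=C/C(O[Li])c1c([Li])ccc(OCc2ccccc2)c1OC | intermediate (not isolated)
21 | (E)-1-[3-(benzyloxy)-6-{[2,5-bis(benzyloxy)-4-methoxy-7-methylnaphthalen-1-yl](hydroxy)methyl}-2-methoxyphenyl]but-2-en-1-ol (mixture of racemic diastereomers) | C/C=C/C(O)c1c(OC)c(OCc2ccccc2)ccc1C(O)c1c(OCc2ccccc2)cc(OC)c2c(OCc3ccccc3)cc(C)cc12 | intermediate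
22 | (E)-1-{3-(benzyloxy)-6-[2,5-bis(benzyloxy)-4-methoxy-7-methylnaphthalene-1-carbonyl]-2-methoxyphenyl}but-2-en-1-one | C/C=C/C(=O)c1c(OC)c(OCc2ccccc2)ccc1C(=O)c1c(OCc2ccccc2)cc(OC)c2c(OCc3ccccc3)cc(C)cc12 | intermediate (key-step precursor)
23 | ketyl radical anion of 22 (radical on C1', negative charge on its oxygen) | C/C=C/C(=O)c1c(OC)c(OCc2ccccc2)ccc1[C]([O-])c1c(OCc2ccccc2)cc(OC)c2c(OCc3ccccc3)cc(C)cc12 | intermediate (not isolated)
24 | rac-(3S,4S)-7-(benzyloxy)-4-[2,5-bis(benzyloxy)-4-methoxy-7-methylnaphthalen-1-yl]-4-hydroxy-8-methoxy-3-methyl-3,4-dihydronaphthalen-1(2H)-one (aryl trans to methyl; one enantiomer drawn) | C[C@H]1CC(=O)c2c(OC)c(OCc3ccccc3)ccc2[C@]1(O)c1c(OCc2ccccc2)cc(OC)c2c(OCc3ccccc3)cc(C)cc12 | intermediate (key-step product)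
25 | 7-(benzyloxy)-4-[2,5-bis(benzyloxy)-4-methoxy-7-methylnaphthalen-1-yl]-8-methoxy-3-methylnaphthalen-1(2H)-one | CC1=C(c2c(OCc3ccccc3)cc(OC)c3c(OCc4ccccc4)cc(C)cc23)c2ccc(OCc3ccccc3)c(OC)c2C(=O)C1 | intermediate (not isolated)
26 | 7-(benzyloxy)-4-[2,5-bis(benzyloxy)-4-methoxy-7-methylnaphthalen-1-yl]-8-methoxy-3-methylnaphthalen-1-ol (racemic about the axis) | Cc1cc(O)c2c(OC)c(OCc3ccccc3)ccc2c1-c1c(OCc2ccccc2)cc(OC)c2c(OCc3ccccc3)cc(C)cc12 | intermediate
27 | 5-(4,6-dihydroxy-5-methoxy-2-methylnaphthalen-1-yl)-8-methoxy-3-methylnaphthalene-1,6-diol (CNP0147277.0, racemic about the axis) | COc1cc(O)c(-c2c(C)cc(O)c3c(OC)c(O)ccc23)c2cc(C)cc(O)c12 | target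

**Step count**

Total: 16 steps. Longest linear sequence: 12 steps (steps 1–7, then 12–16); steps 8–11 form the second branch.

**Steps most likely to fail**

Step 14. The ketyl may be protonated and reduced further before it closes (the resulting alkoxide would then add to the neighbouring carbonyl and end as a lactol or isobenzofuran), it may dimerise, or the enone may simply be saturated. SmI2 (divalent samarium) in THF with t-BuOH would be tried first as the like-for-like chemical reductant. The fallback changes the umpolung from a ketyl to a phthalide carbanion, sets out from 16 and 12 and comes back at 24. Pinnick oxidation of 16 (NaClO2, NaH2PO4, 2-methylbut-2-ene, t-BuOH/H2O) should give 3-(benzyloxy)-6-bromo-2-methoxybenzoic acid F1. Treatment with n-BuLi (2.1 equiv, THF, −78 °C) forms the ortho-lithiated lithium benzoate, which adds to aldehyde 12; acidification closes the lactone to 6-(benzyloxy)-3-[2,5-bis(benzyloxy)-4-methoxy-7-methylnaphthalen-1-yl]-7-methoxy-2-benzofuran-1(3H)-one F2. Deprotonation of the lactone CH (the future C1') with LiN(SiMe3)2 in THF at −78 °C and addition of methyl crotonate 4 should give, by Michael addition to C2' and Dieckmann attack of the ester enolate on the lactone carbonyl, methyl 7-(benzyloxy)-4-[2,5-bis(benzyloxy)-4-methoxy-7-methylnaphthalen-1-yl]-4-hydroxy-8-methoxy-3-methyl-1-oxo-1,2,3,4-tetrahydronaphthalene-2-carboxylate F3. Krapcho dealkoxycarbonylation (LiCl, wet DMSO, 140 °C) then leads to 24; loss of water at this stage would give 26 directly and would be equally acceptable.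

Step 12. The new aryllithium may be quenched by proton transfer within the alkoxide aggregate during the exchange (net debromination), or the aggregated dilithio species may add only sluggishly to the hindered, electron-rich aldehyde. The fallback protects the alcohol, sets out from 19 and comes back at 21. Silylation (TBSCl, imidazole, DMF) gives tert-butyl{[(E)-1-(3-(benzyloxy)-6-bromo-2-methoxyphenyl)but-2-en-1-yl]oxy}dimethylsilane F4. Bromine–lithium exchange with n-BuLi (1.05 equiv, THF, −78 °C) and addition of 12 give [2,5-bis(benzyloxy)-4-methoxy-7-methylnaphthalen-1-yl]{4-(benzyloxy)-2-[(E)-1-{[tert-butyl(dimethyl)silyl]oxy}but-2-en-1-yl]-3-methoxyphenyl}methanol F5. Desilylation with Bu4NF in THF returns diol 21.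

Step 5. The electron-rich naphthol may be over-oxidised under O2 (quinone formation or oxidative coupling at its free para position), or the dehydrogenation may stall. The fallback replaces catalytic dehydrogenation by halogenation and elimination, sets out from 7 and comes back at 9. α-Bromination with CuBr2 (EtOAc/CHCl3, reflux) gives 6-(benzyloxy)-2-bromo-8-methoxy-3-methyl-3,4-dihydronaphthalen-1(2H)-one F6. Dehydrobromination with LiBr and Li2CO3 in DMF at 120 °C gives the enone, which tautomerises to 9.

**Further compounds**

F1 | step 14 | 3-(benzyloxy)-6-bromo-2-methoxybenzoic acid | COc1c(OCc2ccccc2)ccc(Br)c1C(=O)O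
F2 | step 14 | 6-(benzyloxy)-3-[2,5-bis(benzyloxy)-4-methoxy-7-methylnaphthalen-1-yl]-7-methoxy-2-benzofuran-1(3H)-one (racemic) | O=C1OC(c2c(OCc3ccccc3)cc(OC)c3c(OCc4ccccc4)cc(C)cc23)c2ccc(OCc3ccccc3)c(OC)c12
F3 | step 14 | methyl 7-(benzyloxy)-4-[2,5-bis(benzyloxy)-4-methoxy-7-methylnaphthalen-1-yl]-4-hydroxy-8-methoxy-3-methyl-1-oxo-1,2,3,4-tetrahydronaphthalene-2-carboxylate (mixture of diastereomers) | COC(=O)C1C(C)C(O)(c2c(OCc3ccccc3)cc(OC)c3c(OCc4ccccc4)cc(C)cc23)c2ccc(OCc3ccccc3)c(OC)c2C1=O
F4 | step 12 | tert-butyl{[(E)-1-(3-(benzyloxy)-6-bromo-2-methoxyphenyl)but-2-en-1-yl]oxy}dimethylsilane (racemic) | C/C=C/C(O[Si](C)(C)C(C)(C)C)c1c(Br)ccc(OCc2ccccc2)c1OC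
F5 | step 12 | [2,5-bis(benzyloxy)-4-methoxy-7-methylnaphthalen-1-yl]{4-(benzyloxy)-2-[(E)-1-{[tert-butyl(dimethyl)silyl]oxy}but-2-en-1-yl]-3-methoxyphenyl}methanol (mixture of diastereomers) | C/C=C/C(O[Si](C)(C)C(C)(C)C)c1c(OC)c(OCc2ccccc2)ccc1C(O)c1c(OCc2ccccc2)cc(OC)c2c(OCc3ccccc3)cc(C)cc12
F6 | step 5 | 6-(benzyloxy)-2-bromo-8-methoxy-3-methyl-3,4-dihydronaphthalen-1(2H)-one (mixture of diastereomers) | CC1Cc2cc(OCc3ccccc3)cc(OC)c2C(=O)C1Br
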